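Numbering: C1 prenyl bridgehead, C2–C3–C4 enolised β-diketone (aroyl on C3), C5 geranyl bridgehead, C6 CH2, C7 CH(geranyl), C8 CMe2, C9 bridging ketone; ring A = C1–C9–C5–C6–C7–C8, ring B = C1–C2–C3–C4–C5–C9. Enabling feature: C8 of ring A is a quaternary gem-dimethyl carbon between C1 and C7, so it can arise from an isopropenyl group on C1 by adding a C7 alkenylpalladium and a hydride across its C=C; the alkylpalladium formed has no β-hydrogen.
Cuts (retrosynthesis): C3–aroyl; the C7 side chain at its CH2–CH= bond; C5–geranyl; C7–C8 of ring A together with one C–H of a C8 methyl (reductive Heck); C5–C9 of ring B (vinylogous Dieckmann); C3–C4 (Claisen acylation); C1–prenyl (deconjugative alkylation).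
Forward: an acyclic keto ester holding the C1 quaternary carbon is extended and closed to ring B with a 2-bromoallyl arm on C5; ring A is closed by the palladium step; the C5, C7 and C3 substituents follow in that order, then the enol ether and silyl ethers are removed.
Stereochemistry: C5 follows C1 in the ring A closure, since only the cis epimer can bridge and C5 equilibrates. Material is racemic up to the bicycle, because C5 is labile and an earlier alkylation catalyst could therefore not fix C1. A chiral bis-lithium amide resolves the bicycle kinetically during the bridgehead geranylation, which fixes C1 and C5. C7 comes from exo-face hydroboration; both E alkenes come from geranyl bromide and a syn-carboalumination.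

Key step: step 7

Assumption 1: which antipode of 12 a given hand of the amide deprotonates faster must be found on the first run; the route is written for the (1R,5S) enantiomer, and the amide, available in either hand from 1-phenylethylamine, is chosen to match it.
Assumption 2: 11 is a vinylogous acid; it is written as the diketone but should rest partly as its C9 enol, through which the two C5 epimers interconvert.

Step 1
Reactants: 1 methyl acetoacetate; 2 acetone
Product: 3 methyl 2-acetyl-3-methylbut-2-enoate
Conditions: TiCl4, pyridine, THF, 0 °C → rt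
Reagents that add atoms: none
Why: TiCl4/pyridine-mediated Knoevenagel condensation, in which the Lewis acid activates the ketone and binds the water so that even acetone condenses with the acetoacetate to the tetrasubstituted alkene.

Step 2
Reactants: 3 methyl 2-acetyl-3-methylbut-2-enoate; 4 prenyl bromide
Product: 6 rac-methyl 2-acetyl-5-methyl-2-(prop-1-en-2-yl)hex-4-enoate, via sodium dienolate 5 (not isolated)
Conditions: NaH, THF, 0 °C; then 4, 0 °C → rt
Reagents that add atoms: none
Why: Deconjugative alkylation, in which NaH removes a γ-hydrogen of the isopropylidene group to give the fully conjugated dienolate and the allylic bromide alkylates its α-carbon (SN2), creating the quaternary carbon (future C1, racemic) with isopropenyl and prenyl groups.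

Step 3
Reactants: 7 4-bromopent-4-enoic acid
Product: 8 4-bromopent-4-enoyl chloride
Conditions: (COCl)2, DMF (cat.), CH2Cl2, 0 °C → rt
Reagents that add atoms: oxalyl chloride ClC(=O)C(Cl)=O
Why: Standard acid chloride formation through the Vilsmeier-type chloroiminium species, which leaves the alkenyl bromide untouched.

Step 4
Reactants: 6 rac-methyl 2-acetyl-5-methyl-2-(prop-1-en-2-yl)hex-4-enoate; 8 4-bromopent-4-enoyl chloride
Product: 9 rac-methyl 8-bromo-2-(3-methylbut-2-en-1-yl)-3,5-dioxo-2-(prop-1-en-2-yl)non-8-enoate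
Conditions: MgBr2·OEt2, i-Pr2NEt, CH2Cl2, 0 °C → rt; aq HCl work-up
Reagents that add atoms: none
Why: Crossed Claisen acylation of a ketone under soft enolisation, where the acetyl methyl is the only enolisable position of 6 and the magnesium chelate directs the acid chloride to carbon to give the 1,3-diketone.

Step 5
Reactants: 9 rac-methyl 8-bromo-2-(3-methylbut-2-en-1-yl)-3,5-dioxo-2-(prop-1-en-2-yl)non-8-enoate
Product: 10 rac-methyl (4E)-8-bromo-5-methoxy-2-(3-methylbut-2-en-1-yl)-3-oxo-2-(prop-1-en-2-yl)nona-4,8-dienoate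
Conditions: HC(OMe)3, MeOH, TsOH·H2O (cat.), rt
Reagents that add atoms: trimethyl orthoformate COC(OC)OC; methanol CO
Why: Acid-catalysed enol ether formation from a 1,3-diketone, in which methanol attacks the unhindered C5 carbonyl and not the C3 carbonyl beside the quaternary carbon (as in the selective mono-etherification of 4,4-disubstituted cyclohexane-1,3-diones), so the vinylogous ester keeps its carbonyl at C3.

Step 6
Reactants: 10 rac-methyl (4E)-8-bromo-5-methoxy-2-(3-methylbut-2-en-1-yl)-3-oxo-2-(prop-1-en-2-yl)nona-4,8-dienoate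
Product: 11 rac-(4S,6R)-4-(2-bromoprop-2-en-1-yl)-3-methoxy-6-(3-methylbut-2-en-1-yl)-6-(prop-1-en-2-yl)cyclohex-2-ene-1,5-dione
Conditions: LiN(SiMe3)2 (2.2 equiv), THF, −78 → 0 °C; then AcOH
Reagents that add atoms: none
Why: Vinylogous Dieckmann (intramolecular Claisen) condensation, in which the amide removes a γ-hydrogen of the β-methoxy enone (the CH2 that becomes C5), the dienolate closes ring B onto the methyl ester (6-exo-trig) and the stabilised product enolate drives the reaction, the new C5 centre being left as an equilibrating epimer mixture of which the cis form is drawn.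

Step 7
Reactants: 11 rac-(4S,6R)-4-(2-bromoprop-2-en-1-yl)-3-methoxy-6-(3-methylbut-2-en-1-yl)-6-(prop-1-en-2-yl)cyclohex-2-ene-1,5-dione
Product: 12 rac-(1R,5S)-4-methoxy-8,8-dimethyl-7-methylidene-1-(3-methylbut-2-en-1-yl)bicyclo[3.3.1]non-3-ene-2,9-dione
Conditions: Pd(OAc)2 (10 mol%), PPh3 (25 mol%), HCO2Na (1.3 equiv), Et4NCl, DMF, 80 °C
Reagents that add atoms: none
Why: Zerovalent palladium formed from Pd(OAc)2 and PPh3 inserts into the C7–Br bond, and in the keto tautomer whose arm is axial and cis to the isopropenyl group the alkenylpalladium adds syn across that C=C, C7 bonding to the internal carbon C8 and palladium moving to the terminal CH2; formate then exchanges onto this neopentyl palladium, loses CO2 and delivers hydride, so the CH2 becomes the second methyl of C8 and C7 is left as an exocyclic methylene. The closest known reaction type is the reductive Heck cyclisation, that is, intramolecular Heck reactions that build quaternary carbons and bridged six-membered rings with formate interception of a σ-alkylpalladium lacking β-hydrogen. Ring A (C1–C9–C5–C6–C7–C8) closes 6-exo-trig; the 7-endo mode is disfavoured, and the C3=C4 enol ether offers only 4-exo or 5-endo alternatives. The one new stereocentre, C5, is dictated by C1: only the epimer with the arm cis (1,3-diaxial) to the isopropenyl group can bridge, and because the C5 epimers interconvert through the C9 enol under the weakly basic conditions all material should funnel into the (1R*,5S*) bicycle, while C8 becomes quaternary but not stereogenic. The step needs hydride transfer after and not before insertion, and must outrun attack of the enolate oxygen on palladium (furan formation) and onward insertion of the neopentyl palladium into the prenyl or new methylene group; sparingly soluble HCO2Na keeps the formate concentration low while the alkenylpalladium waits for the reactive tautomer, PPh3 disfavours C–O reductive elimination, and the missing β-hydrogen makes formate capture the fastest exit once C7–C8 exists.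

Step 8
Reactants: 12 rac-(1R,5S)-4-methoxy-8,8-dimethyl-7-methylidene-1-(3-methylbut-2-en-1-yl)bicyclo[3.3.1]non-3-ene-2,9-dione; 13 geranyl bromide
Product: 15 (1R,5S)-5-[(2E)-3,7-dimethylocta-2,6-dien-1-yl]-4-methoxy-8,8-dimethyl-7-methylidene-1-(3-methylbut-2-en-1-yl)bicyclo[3.3.1]non-3-ene-2,9-dione, via bridgehead organolithium 14 (not isolated)
Conditions: dilithium amide of 1,2-diphenyl-N,N′-bis(1-phenylethyl)ethane-1,2-diamine (0.55 equiv, from the diamine and n-BuLi; all-like diastereomer, of the handedness that delivers (1R,5S)-15), LiCl, THF, −100 °C; then 13, −100 → −60 °C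
Reagents that add atoms: none
Why: Kinetic resolution by enantioselective bridgehead lithiation with a C2-symmetric chiral bis-lithium amide, a reaction established for the bridgehead prenylation of closely related bicyclo[3.3.1]nonane-2,9-dione methyl enol ethers, in which the C5–H of one enantiomer is removed faster and the configurationally locked carbanion is alkylated by the allylic bromide (SN2), so that 15 carries C1 and C5 of the target while the slower antipode of 12 is recovered.

Step 9
Reactants: 16 5-bromo-2-methylpent-2-ene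
Product: 17 6-methylhept-5-en-1-yne
Conditions: LiC≡CH·H2NCH2CH2NH2, DMSO, 10 °C → rt
Reagents that add atoms: lithium acetylide–ethylenediamine complex [Li]C#C.NCCN
Why: SN2 alkylation of lithium acetylide by the primary homoallylic bromide in a dipolar aprotic solvent.

Step 10
Reactants: 17 6-methylhept-5-en-1-yne
Product: 19 (1E)-1-iodo-2,6-dimethylhepta-1,5-diene, via alkenylalane 18 (not isolated)
Conditions: AlMe3, Cp2ZrCl2 (0.25 equiv), CH2Cl2, 0 °C → rt; then I2, THF, −30 → 0 °C
Reagents that add atoms: trimethylaluminium C[Al](C)C; iodine II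
Why: Negishi zirconium-catalysed carboalumination, in which methyl and aluminium add syn to the terminal alkyne with aluminium on the terminal carbon, followed by iodinolysis with retention to give the E-alkenyl iodide.

Step 11
Reactants: 15 (1R,5S)-5-[(2E)-3,7-dimethylocta-2,6-dien-1-yl]-4-methoxy-8,8-dimethyl-7-methylidene-1-(3-methylbut-2-en-1-yl)bicyclo[3.3.1]non-3-ene-2,9-dione; 19 (1E)-1-iodo-2,6-dimethylhepta-1,5-diene
Product: 21 (1R,5S,7S)-5,7-bis[(2E)-3,7-dimethylocta-2,6-dien-1-yl]-4-methoxy-8,8-dimethyl-1-(3-methylbut-2-en-1-yl)bicyclo[3.3.1]non-3-ene-2,9-dione, via alkylborane 20 (not isolated)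
Conditions: 9-BBN (1.3 equiv), THF, 0 °C → rt; then 19, Pd(dppf)Cl2 (5 mol%), AsPh3, Cs2CO3, DMF/H2O, rt
Reagents that add atoms: none
Why: Hydroboration followed by B-alkyl Suzuki–Miyaura coupling, in which 9-BBN adds only to the 1,1-disubstituted C7 methylene (the trisubstituted alkenes and hindered carbonyls react far more slowly), boron going to the terminal carbon and hydrogen to C7 from the open exo face because the endo face is covered by the C2–C4 bridge of ring B, which makes the new CH2 group endo (7S), and the primary alkylborane then couples with the alkenyl iodide with retention of its E geometry.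

Step 12
Reactants: 22 3,4-dihydroxybenzoic acid
Product: 23 tert-butyldimethylsilyl 3,4-bis[(tert-butyldimethylsilyl)oxy]benzoate
Conditions: TBSCl (3.5 equiv), imidazole, DMF, rt
Reagents that add atoms: tert-butyl(chloro)dimethylsilane CC(C)(C)[Si](C)(C)Cl
Why: Imidazole-promoted silylation of both phenols and the carboxylic acid.

Step 13
Reactants: 23 tert-butyldimethylsilyl 3,4-bis[(tert-butyldimethylsilyl)oxy]benzoate
Product: 24 3,4-bis[(tert-butyldimethylsilyl)oxy]benzoyl chloride
Conditions: (COCl)2, DMF (cat.), CH2Cl2, 0 °C → rt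
Reagents that add atoms: oxalyl chloride ClC(=O)C(Cl)=O
Why: Direct conversion of a silyl ester into the acid chloride by the chloroiminium reagent under neutral conditions, with loss of the silyl chloride and survival of the aryl silyl ethers.

Step 14
Reactants: 21 (1R,5S,7S)-5,7-bis[(2E)-3,7-dimethylocta-2,6-dien-1-yl]-4-methoxy-8,8-dimethyl-1-(3-methylbut-2-en-1-yl)bicyclo[3.3.1]non-3-ene-2,9-dione; 24 3,4-bis[(tert-butyldimethylsilyl)oxy]benzoyl chloride
Product: 26 (1S,5S,7S)-3-{3,4-bis[(tert-butyldimethylsilyl)oxy]benzoyl}-5,7-bis[(2E)-3,7-dimethylocta-2,6-dien-1-yl]-4-methoxy-8,8-dimethyl-1-(3-methylbut-2-en-1-yl)bicyclo[3.3.1]non-3-ene-2,9-dione, via C3-lithio enone 25 (not isolated)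
Conditions: lithium 2,2,6,6-tetramethylpiperidide (from 2,2,6,6-tetramethylpiperidine and n-BuLi), THF, −78 °C; then 24, −78 → −40 °C
Reagents that add atoms: none
Why: Vinylic lithiation and C-acylation of a β-methoxy enone, where with both bridgeheads quaternary the C3–H is the only acidic position, the hindered amide removes it without adding to the carbonyls, and the alkenyllithium is acylated by the aroyl chloride as known for C3 benzoylation in this ring system.

Step 15
Reactants: 26 (1S,5S,7S)-3-{3,4-bis[(tert-butyldimethylsilyl)oxy]benzoyl}-5,7-bis[(2E)-3,7-dimethylocta-2,6-dien-1-yl]-4-methoxy-8,8-dimethyl-1-(3-methylbut-2-en-1-yl)bicyclo[3.3.1]non-3-ene-2,9-dione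
Product: 27 oblongifolin D
Conditions: LiOH, dioxane/H2O (degassed, argon), 90 °C; then aq HCl to pH 3
Reagents that add atoms: lithium hydroxide [Li+].[OH-]
Why: Conjugate addition–elimination of hydroxide at C4 of the doubly activated vinylogous ester releases methanol and gives the delocalised triketone enolate, which resists retro-Claisen cleavage, while the same base cleaves the aryl silyl ethers and acidification under argon frees the enol and catechol without touching C1, C5 or C7.

Compound list
1 | methyl acetoacetate | CC(=O)CC(=O)OC | starting material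
2 | acetone | CC(C)=O | starting material
3 | methyl 2-acetyl-3-methylbut-2-enoate | CC(=O)C(C(=O)OC)=C(C)C | intermediate
4 | prenyl bromide (1-bromo-3-methylbut-2-ene) | CC(C)=CCBr | starting material
5 | sodium 3-(methoxycarbonyl)-4-methylpenta-2,4-dien-2-olate (dienolate of 3) | CC([O-])=C(C(C)=C)C(=O)OC.[Na+] | intermediate (not isolated)
6 | methyl 2-acetyl-5-methyl-2-(prop-1-en-2-yl)hex-4-enoate; racemic, the (R) enantiomer that ends up in the target is drawn | CC(=O)[C@@](CC=C(C)C)(C(C)=C)C(=O)OC | intermediate
7 | 4-bromopent-4-enoic acid | OC(=O)CCC(Br)=C | starting material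
8 | 4-bromopent-4-enoyl chloride | ClC(=O)CCC(Br)=C | intermediate
9 | methyl 8-bromo-2-(3-methylbut-2-en-1-yl)-3,5-dioxo-2-(prop-1-en-2-yl)non-8-enoate; racemic, (2R) drawn; largely enolised | COC(=O)[C@](CC=C(C)C)(C(C)=C)C(=O)CC(=O)CCC(Br)=C | intermediate
10 | methyl (4E)-8-bromo-5-methoxy-2-(3-methylbut-2-en-1-yl)-3-oxo-2-(prop-1-en-2-yl)nona-4,8-dienoate; racemic, (2R) drawn | COC(=O)[C@](CC=C(C)C)(C(C)=C)C(=O)/C=C(/OC)CCC(Br)=C | intermediate
11 | (4S,6R)-4-(2-bromoprop-2-en-1-yl)-3-methoxy-6-(3-methylbut-2-en-1-yl)-6-(prop-1-en-2-yl)cyclohex-2-ene-1,5-dione; racemic; bromoallyl cis to isopropenyl drawn, in equilibrium with its C4 epimer and the 5-enol | COC1=CC(=O)[C@@](CC=C(C)C)(C(C)=C)C(=O)[C@H]1CC(Br)=C | intermediate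
12 | (1R,5S)-4-methoxy-8,8-dimethyl-7-methylidene-1-(3-methylbut-2-en-1-yl)bicyclo[3.3.1]non-3-ene-2,9-dione; racemic, the enantiomer carried forward is drawn | C=C1C[C@@H]2C(=O)[C@@](CC=C(C)C)(C(=O)C=C2OC)C1(C)C | intermediate
13 | geranyl bromide ((2E)-1-bromo-3,7-dimethylocta-2,6-diene) | CC(C)=CCC/C(C)=C/CBr | starting material
14 | C5-lithio derivative of (1R,5S)-12 | C=C1C[C@]2([Li])C(=O)[C@@](CC=C(C)C)(C(=O)C=C2OC)C1(C)C | intermediate (not isolated)
15 | (1R,5S)-5-[(2E)-3,7-dimethylocta-2,6-dien-1-yl]-4-methoxy-8,8-dimethyl-7-methylidene-1-(3-methylbut-2-en-1-yl)bicyclo[3.3.1]non-3-ene-2,9-dione; single enantiomer | C=C1C[C@]2(C/C=C(\C)CCC=C(C)C)C(=O)[C@@](CC=C(C)C)(C(=O)C=C2OC)C1(C)C | intermediate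
16 | 5-bromo-2-methylpent-2-ene | CC(C)=CCCBr | starting material
17 | 6-methylhept-5-en-1-yne | C#CCCC=C(C)C | intermediate
18 | [(1E)-2,6-dimethylhepta-1,5-dien-1-yl]dimethylalane | C[Al](C)/C=C(\C)CCC=C(C)C | intermediate (not isolated)
19 | (1E)-1-iodo-2,6-dimethylhepta-1,5-diene | I/C=C(\C)CCC=C(C)C | intermediate
20 | (1R,5S,7S)-7-[(9-borabicyclo[3.3.1]nonan-9-yl)methyl]-5-[(2E)-3,7-dimethylocta-2,6-dien-1-yl]-4-methoxy-8,8-dimethyl-1-(3-methylbut-2-en-1-yl)bicyclo[3.3.1]non-3-ene-2,9-dione; boryl-methyl group endo | C1CCC2CCCC1B2C[C@H]3C[C@]4(C/C=C(\C)CCC=C(C)C)C(=O)[C@@](CC=C(C)C)(C(=O)C=C4OC)C3(C)C | intermediate (not isolated)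
21 | (1R,5S,7S)-5,7-bis[(2E)-3,7-dimethylocta-2,6-dien-1-yl]-4-methoxy-8,8-dimethyl-1-(3-methylbut-2-en-1-yl)bicyclo[3.3.1]non-3-ene-2,9-dione; C7 geranyl endo | CC(C)=CCC/C(C)=C/C[C@H]1C[C@]2(C/C=C(\C)CCC=C(C)C)C(=O)[C@@](CC=C(C)C)(C(=O)C=C2OC)C1(C)C | intermediate
22 | 3,4-dihydroxybenzoic acid | OC(=O)c1ccc(O)c(O)c1 | starting material
23 | tert-butyldimethylsilyl 3,4-bis[(tert-butyldimethylsilyl)oxy]benzoate | CC(C)(C)[Si](C)(C)OC(=O)c1ccc(O[Si](C)(C)C(C)(C)C)c(O[Si](C)(C)C(C)(C)C)c1 | intermediate
24 | 3,4-bis[(tert-butyldimethylsilyl)oxy]benzoyl chloride | ClC(=O)c1ccc(O[Si](C)(C)C(C)(C)C)c(O[Si](C)(C)C(C)(C)C)c1 | intermediate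
25 | C3-lithio derivative of 21 | CC(C)=CCC/C(C)=C/C[C@H]1C[C@]2(C/C=C(\C)CCC=C(C)C)C(=O)[C@@](CC=C(C)C)(C(=O)C([Li])=C2OC)C1(C)C | intermediate (not isolated)
26 | (1S,5S,7S)-3-{3,4-bis[(tert-butyldimethylsilyl)oxy]benzoyl}-5,7-bis[(2E)-3,7-dimethylocta-2,6-dien-1-yl]-4-methoxy-8,8-dimethyl-1-(3-methylbut-2-en-1-yl)bicyclo[3.3.1]non-3-ene-2,9-dione; same spatial arrangement as 21, the C1 descriptor changes only through the priority rules | CC(C)=CCC/C(C)=C/C[C@H]1C[C@]2(C/C=C(\C)CCC=C(C)C)C(=O)[C@@](CC=C(C)C)(C(=O)C(C(=O)c3ccc(O[Si](C)(C)C(C)(C)C)c(O[Si](C)(C)C(C)(C)C)c3)=C2OC)C1(C)C | intermediate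
27 | oblongifolin D, (1S,5S,7S)-3-(3,4-dihydroxybenzoyl)-5,7-bis[(2E)-3,7-dimethylocta-2,6-dien-1-yl]-4-hydroxy-8,8-dimethyl-1-(3-methylbut-2-en-1-yl)bicyclo[3.3.1]non-3-ene-2,9-dione | CC(C)=CCC/C(C)=C/C[C@H]1C[C@]2(C/C=C(\C)CCC=C(C)C)C(=O)[C@@](CC=C(C)C)(C(=O)C(C(=O)c3ccc(O)c(O)c3)=C2O)C1(C)C | target

Total step count: 15. Longest linear sequence: 10 steps (steps 1, 2, 4, 5, 6, 7, 8, 11, 14, 15).

Steps most likely to fail

1. Step 7. Only the keto tautomer of 11 with an axial arm can cyclise. While the alkenylpalladium waits for it, hydride may be transferred too early, or the enolate oxygen may attack palladium and close a furan. Fallback: set out from 6 and build the ring closure on an alkyne under acidic, enolate-free conditions. Acylation of 6 with commercial pent-4-ynoyl chloride under the step 4 conditions should give methyl 2-(3-methylbut-2-en-1-yl)-3,5-dioxo-2-(prop-1-en-2-yl)non-8-ynoate F1. Orthoformate treatment as in step 5 should give methyl (4E)-5-methoxy-2-(3-methylbut-2-en-1-yl)-3-oxo-2-(prop-1-en-2-yl)non-4-en-8-ynoate F2. LiN(SiMe3)2 (3.3 equiv, one extra for the alkyne C–H) should close it to 3-methoxy-6-(3-methylbut-2-en-1-yl)-6-(prop-1-en-2-yl)-4-(prop-2-yn-1-yl)cyclohex-2-ene-1,5-dione F3. A palladium hydride-initiated reductive enyne cyclisation (Pd2(dba)3·CHCl3, P(o-tol)3, AcOH, Et3SiH, toluene, rt → 50 °C) then places palladium on C7 by hydropalladation of the alkyne, inserts the isopropenyl group 6-exo, and reduces the neopentyl palladium with the silane. The route is rejoined at 12.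

2. Step 8. The rate difference between the two enantiomers in the bridgehead deprotonation may be too small, or lithiation at C3 may compete, so that 15 is formed with insufficient enantiomeric purity. Fallback: set out from 12, geranylate the whole racemate with the achiral base LiN(i-Pr)2 (THF, −78 °C, then 13), and separate the racemic product by preparative chromatography on a chiral stationary phase (amylose tris(3,5-dimethylphenylcarbamate)). This removes the unwanted (1S,5R)-5-[(2E)-3,7-dimethylocta-2,6-dien-1-yl]-4-methoxy-8,8-dimethyl-7-methylidene-1-(3-methylbut-2-en-1-yl)bicyclo[3.3.1]non-3-ene-2,9-dione F4, and the route is rejoined at 15.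

3. Step 11. Hydroboration of the methylene group beside the quaternary C8 may be slow enough for 9-BBN to reduce the C2 carbonyl. The β-branched alkylborane may transmetalate sluggishly and protodeboronate, and incomplete exo-face selectivity would pass unnoticed in the one-pot procedure. Fallback: set out from 15, hydroborate as before, but oxidise 20 (NaBO3·4H2O, THF/H2O) to (1R,5S,7S)-5-[(2E)-3,7-dimethylocta-2,6-dien-1-yl]-7-(hydroxymethyl)-4-methoxy-8,8-dimethyl-1-(3-methylbut-2-en-1-yl)bicyclo[3.3.1]non-3-ene-2,9-dione F5, at which stage C7 epimers can be separated and assigned. An Appel reaction (I2, PPh3, imidazole, CH2Cl2) should give the 7-(iodomethyl) analogue, (1R,5S,7S)-5-[(2E)-3,7-dimethylocta-2,6-dien-1-yl]-7-(iodomethyl)-4-methoxy-8,8-dimethyl-1-(3-methylbut-2-en-1-yl)bicyclo[3.3.1]non-3-ene-2,9-dione F6. The polarity of the coupling is then reversed in a Negishi reaction of F6 with chloro[(1E)-2,6-dimethylhepta-1,5-dien-1-yl]zinc F7 (from 19 with t-BuLi, then ZnCl2) under Pd2(dba)3, P(c-C5H9)3 and N-methylimidazole in THF/NMP. The route is rejoined at 21.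

Further compounds
F1 | step 7 | methyl 2-(3-methylbut-2-en-1-yl)-3,5-dioxo-2-(prop-1-en-2-yl)non-8-ynoate (racemic, (2R) drawn) | COC(=O)[C@](CC=C(C)C)(C(C)=C)C(=O)CC(=O)CCC#C
F2 | step 7 | methyl (4E)-5-methoxy-2-(3-methylbut-2-en-1-yl)-3-oxo-2-(prop-1-en-2-yl)non-4-en-8-ynoate (racemic, (2R) drawn) | COC(=O)[C@](CC=C(C)C)(C(C)=C)C(=O)/C=C(/OC)CCC#C
F3 | step 7 | (4S,6R)-3-methoxy-6-(3-methylbut-2-en-1-yl)-6-(prop-1-en-2-yl)-4-(prop-2-yn-1-yl)cyclohex-2-ene-1,5-dione (racemic, cis epimer drawn) | COC1=CC(=O)[C@@](CC=C(C)C)(C(C)=C)C(=O)[C@H]1CC#C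
F4 | step 8 | (1S,5R)-5-[(2E)-3,7-dimethylocta-2,6-dien-1-yl]-4-methoxy-8,8-dimethyl-7-methylidene-1-(3-methylbut-2-en-1-yl)bicyclo[3.3.1]non-3-ene-2,9-dione (enantiomer of 15) | C=C1C[C@@]2(C/C=C(\C)CCC=C(C)C)C(=O)[C@](CC=C(C)C)(C(=O)C=C2OC)C1(C)C
F5 | step 11 | (1R,5S,7S)-5-[(2E)-3,7-dimethylocta-2,6-dien-1-yl]-7-(hydroxymethyl)-4-methoxy-8,8-dimethyl-1-(3-methylbut-2-en-1-yl)bicyclo[3.3.1]non-3-ene-2,9-dione | OC[C@H]1C[C@]2(C/C=C(\C)CCC=C(C)C)C(=O)[C@@](CC=C(C)C)(C(=O)C=C2OC)C1(C)C
F6 | step 11 | (1R,5S,7S)-5-[(2E)-3,7-dimethylocta-2,6-dien-1-yl]-7-(iodomethyl)-4-methoxy-8,8-dimethyl-1-(3-methylbut-2-en-1-yl)bicyclo[3.3.1]non-3-ene-2,9-dione | IC[C@H]1C[C@]2(C/C=C(\C)CCC=C(C)C)C(=O)[C@@](CC=C(C)C)(C(=O)C=C2OC)C1(C)C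
F7 | step 11 | chloro[(1E)-2,6-dimethylhepta-1,5-dien-1-yl]zinc | Cl[Zn]/C=C(\C)CCC=C(C)C
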